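**Assumption:** 25 is treated as the open hydroxy ketone drawn; a ring-closed hemiketal form in equilibrium with it would be the same substance.

## Retrosynthetic overview

1. The aryl ketone of 25 comes from Weinreb amide 21 and Grignard reagent 22; the amide comes from cis-fused lactone 19, which holds the epimerisable C4 centre cis to the CH2OH arm.
2. Lactone 19 comes from oxidative cleavage of the (E)-propenyl handle of tetrahydrofuran 15 (ozonolysis to lactol 18, then oxidation).
3. Tetrahydrofuran 15 comes from acid-mediated SN1 ring closure of triol 13 (2,3-trans), itself from the anti-selective aldol of lactone 9 with aldehyde 10 and LiAlH4 reduction.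
4. Lactone 9 comes from Johnson–Claisen chirality transfer out of (S)-allylic alcohol 4, made by ketoreductase-catalysed asymmetric reduction of achiral enone 3 (Wittig of 1 + 2); this enzymatic step is the only source of absolute configuration.
5. Ring order: γ-lactone 9 (temporary), then the tetrahydrofuran ring (step 7), then the fused lactol/lactone ring (temporary, steps 8–9, reopened in step 10).

## Route

Step 1
Reactants: 1 (tert-butyldimethylsilyloxy)acetaldehyde; 2 1-(triphenylphosphoranylidene)propan-2-one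
Product: 3 (E)-5-[(tert-butyldimethylsilyl)oxy]pent-3-en-2-one
Conditions: CH2Cl2, rt → 40 °C, 16 h
Reagents that add atoms: none
Why: Wittig olefination with a stabilised acyl ylide gives the (E)-enone selectively and creates no stereocentre.

Step 2
Reactants: 3 (E)-5-[(tert-butyldimethylsilyl)oxy]pent-3-en-2-one
Product: 4 (S,E)-5-[(tert-butyldimethylsilyl)oxy]pent-3-en-2-ol
Conditions: ketoreductase (Prelog-selective NADH-dependent alcohol dehydrogenase, e.g. ADH-A of Rhodococcus ruber), NAD+ (cat.), i-PrOH (20% v/v), KH2PO4/K2HPO4 buffer pH 7.0, 30 °C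
Reagents that add atoms: none
Why: Ketoreductase-catalysed asymmetric ketone reduction, in which the enzyme delivers hydride from NADH to the Re face of the achiral methyl enone (carbonyl only, C=C untouched) to set the (S)-carbinol in very high ee, with isopropanol regenerating the cofactor.

Step 3
Reactants: 4 (S,E)-5-[(tert-butyldimethylsilyl)oxy]pent-3-en-2-ol; 5 triethyl orthoacetate
Product: 7 ethyl (S,E)-3-{[(tert-butyldimethylsilyl)oxy]methyl}hex-4-enoate, via ketene acetal 6 (not isolated)
Conditions: MeC(OEt)3 (6 equiv), EtCO2H (5 mol %), 140 °C, EtOH distilled off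
Reagents that add atoms: none
Why: Johnson–Claisen [3,3]-sigmatropic rearrangement through a chair transition state with the methyl group equatorial transfers the carbinol chirality suprafacially to the new (S)-configured C3 centre and gives the (E)-propenyl group; the few percent of (Z)-isomer, which carries the opposite C3 configuration, is removed on AgNO3-impregnated silica.

Step 4
Reactants: 7 ethyl (S,E)-3-{[(tert-butyldimethylsilyl)oxy]methyl}hex-4-enoate
Product: 9 (S)-4-[(E)-prop-1-en-1-yl]dihydrofuran-2(3H)-one, via hydroxy ester 8 (not isolated)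
Conditions: 1 M HCl (aq)/THF, rt; then p-TsOH (cat.), CH2Cl2, rt
Reagents that add atoms: none
Why: Acidic silyl ether hydrolysis followed by acid-catalysed lactonisation (intramolecular transesterification) of the γ-hydroxy ester, leaving the stereocentre untouched.

Step 5
Reactants: 9 (S)-4-[(E)-prop-1-en-1-yl]dihydrofuran-2(3H)-one; 10 3,4-dimethoxybenzaldehyde
Product: 12 (3S,4R)-3-[(3,4-dimethoxyphenyl)(hydroxy)methyl]-4-[(E)-prop-1-en-1-yl]dihydrofuran-2(3H)-one (both carbinol epimers), via lithium enolate 11 (not isolated)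
Conditions: LiN(i-Pr)2, THF, −78 °C; then 10, −78 °C; AcOH quench at −78 °C
Reagents that add atoms: none
Why: Lithium enolate aldol addition in which the aldehyde attacks the enolate face anti to the C4 propenyl group, setting C3 trans to C4, while the carbinol centre is left as a mixture because it is erased in step 7.

Step 6
Reactants: 12 (3S,4R)-3-[(3,4-dimethoxyphenyl)(hydroxy)methyl]-4-[(E)-prop-1-en-1-yl]dihydrofuran-2(3H)-one
Product: 13 (2R,3R)-2-[(3,4-dimethoxyphenyl)(hydroxy)methyl]-3-[(E)-prop-1-en-1-yl]butane-1,4-diol (both carbinol epimers)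
Conditions: LiAlH4, THF, 0 °C → rt; then Na2SO4·10H2O
Reagents that add atoms: none
Why: Hydride reduction of the lactone to the 1,4-diol touches no stereocentre (the C2 descriptor changes only through CIP priorities).

Step 7
Reactants: 13 (2R,3R)-2-[(3,4-dimethoxyphenyl)(hydroxy)methyl]-3-[(E)-prop-1-en-1-yl]butane-1,4-diol
Product: 15 {(2S,3R,4R)-2-(3,4-dimethoxyphenyl)-4-[(E)-prop-1-en-1-yl]tetrahydrofuran-3-yl}methanol, via benzylic cation 14 (not isolated)
Conditions: (±)-camphor-10-sulfonic acid (10 mol %), CH2Cl2, 0 °C → rt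
Reagents that add atoms: none
Why: Acid-promoted SN1 dehydrative cycloetherification in which both carbinol epimers ionise to the same dimethoxyphenyl-stabilised cation, only the C4 hydroxyl can close a five-membered ring (the other would give an oxetane), and reversible closure places the aryl group trans to the neighbouring CH2OH group (2S).

Step 8
Reactants: 15 {(2S,3R,4R)-2-(3,4-dimethoxyphenyl)-4-[(E)-prop-1-en-1-yl]tetrahydrofuran-3-yl}methanol
Product: 18 (1R,5R,6S)-6-(3,4-dimethoxyphenyl)-3,7-dioxabicyclo[3.3.0]octan-2-ol (both anomers), via ozonide 16 (not isolated), via hydroxy aldehyde 17 (not isolated)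
Conditions: O3, CH2Cl2, −78 °C (Sudan Red 7B end-point); then Me2S, −78 °C → rt
Reagents that add atoms: ozone O=[O+][O-]
Why: Ozonolysis with reductive work-up cleaves the disubstituted alkene much faster than the arenes, and the cis CH2OH group traps the aldehyde at once as the cis-fused lactol, so the epimerisable C4 centre is locked.

Step 9
Reactants: 18 (1R,5R,6S)-6-(3,4-dimethoxyphenyl)-3,7-dioxabicyclo[3.3.0]octan-2-ol
Product: 19 (1R,5R,6S)-6-(3,4-dimethoxyphenyl)-3,7-dioxabicyclo[3.3.0]octan-2-one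
Conditions: TEMPO (10 mol %), PhI(OAc)2 (1.3 equiv), CH2Cl2, rt
Reagents that add atoms: none
Why: Oxoammonium (TEMPO) oxidation of a lactol to the lactone under neutral conditions, with no stereocentre involved.

Step 10
Reactants: 19 (1R,5R,6S)-6-(3,4-dimethoxyphenyl)-3,7-dioxabicyclo[3.3.0]octan-2-one
Product: 20 (3R,4R,5S)-5-(3,4-dimethoxyphenyl)-4-(hydroxymethyl)-N-methoxy-N-methyltetrahydrofuran-3-carboxamide
Conditions: MeNH(OMe)·HCl, i-PrMgCl, THF, −20 → 0 °C; then H2O/aq. NH4Cl; used crude
Reagents that add atoms: N,O-dimethylhydroxylamine hydrochloride CNOC.Cl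
Why: Weinreb aminolysis of the lactone by the magnesium amide made in the flask, under non-Lewis-acidic conditions that spare the benzylic ether and leave the cis ring-fusion configuration in place.

Step 11
Reactants: 20 (3R,4R,5S)-5-(3,4-dimethoxyphenyl)-4-(hydroxymethyl)-N-methoxy-N-methyltetrahydrofuran-3-carboxamide
Product: 21 (3R,4R,5S)-4-{[(tert-butyldimethylsilyl)oxy]methyl}-5-(3,4-dimethoxyphenyl)-N-methoxy-N-methyltetrahydrofuran-3-carboxamide
Conditions: TBSCl, imidazole, DMF, 0 °C → rt
Reagents that add atoms: tert-butyldimethylsilyl chloride CC(C)(C)[Si](C)(C)Cl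
Why: Silyl protection of the primary alcohol stops relactonisation and removes the acidic proton before the Grignard step.

Step 12
Reactants: 21 (3R,4R,5S)-4-{[(tert-butyldimethylsilyl)oxy]methyl}-5-(3,4-dimethoxyphenyl)-N-methoxy-N-methyltetrahydrofuran-3-carboxamide; 22 (3,4,5-trimethoxyphenyl)magnesium bromide
Product: 24 [(3R,4R,5S)-4-{[(tert-butyldimethylsilyl)oxy]methyl}-5-(3,4-dimethoxyphenyl)tetrahydrofuran-3-yl](3,4,5-trimethoxyphenyl)methanone, via magnesium hemiaminal 23 (not isolated)
Conditions: THF, 0 °C → rt; then H2O/aq. NH4Cl, 0 °C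
Reagents that add atoms: none
Why: Weinreb ketone synthesis, in which the chelated tetrahedral adduct persists until work-up, so there is no over-addition and the α-centre is never exposed as a free ketone to the basic reagent.

Step 13
Reactants: 24 [(3R,4R,5S)-4-{[(tert-butyldimethylsilyl)oxy]methyl}-5-(3,4-dimethoxyphenyl)tetrahydrofuran-3-yl](3,4,5-trimethoxyphenyl)methanone
Product: 25 [(3R,4R,5S)-5-(3,4-dimethoxyphenyl)-4-(hydroxymethyl)tetrahydrofuran-3-yl](3,4,5-trimethoxyphenyl)methanone (CNP0271206.4)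
Conditions: HF·pyridine, pyridine, THF, 0 °C → rt
Reagents that add atoms: none
Why: Fluoride-mediated desilylation under buffered, weakly acidic conditions avoids the base that could epimerise the ketone α-centre or open the β-alkoxy ketone by retro-oxa-Michael reaction.

## Compound list

1 | (tert-butyldimethylsilyloxy)acetaldehyde | O=CCO[Si](C)(C)C(C)(C)C | starting material
2 | 1-(triphenylphosphoranylidene)propan-2-one | CC(=O)C=P(c1ccccc1)(c1ccccc1)c1ccccc1 | starting material
3 | (E)-5-[(tert-butyldimethylsilyl)oxy]pent-3-en-2-one | CC(=O)/C=C/CO[Si](C)(C)C(C)(C)C | intermediate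
4 | (S,E)-5-[(tert-butyldimethylsilyl)oxy]pent-3-en-2-ol | C[C@H](O)/C=C/CO[Si](C)(C)C(C)(C)C | intermediate
5 | triethyl orthoacetate (1,1,1-triethoxyethane) | CC(OCC)(OCC)OCC | starting material
6 | ketene acetal: (S,E)-tert-butyl({4-[(1-ethoxyvinyl)oxy]pent-2-en-1-yl}oxy)dimethylsilane | C=C(OCC)O[C@@H](C)/C=C/CO[Si](C)(C)C(C)(C)C | intermediate (not isolated)
7 | ethyl (S,E)-3-{[(tert-butyldimethylsilyl)oxy]methyl}hex-4-enoate | CCOC(=O)C[C@@H](/C=C/C)CO[Si](C)(C)C(C)(C)C | intermediate
8 | hydroxy ester: ethyl (S,E)-3-(hydroxymethyl)hex-4-enoate | CCOC(=O)C[C@@H](/C=C/C)CO | intermediate (not isolated)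
9 | (S)-4-[(E)-prop-1-en-1-yl]dihydrofuran-2(3H)-one | O=C1C[C@@H](/C=C/C)CO1 | intermediate
10 | 3,4-dimethoxybenzaldehyde | COc1ccc(C=O)cc1OC | starting material
11 | lithium enolate of 9 (C4 configuration unchanged) | [Li]OC1=C[C@@H](/C=C/C)CO1 | intermediate (not isolated)
12 | (3S,4R)-3-[(3,4-dimethoxyphenyl)(hydroxy)methyl]-4-[(E)-prop-1-en-1-yl]dihydrofuran-2(3H)-one, both carbinol epimers | O=C1OC[C@H](/C=C/C)[C@H]1C(O)c1ccc(OC)c(OC)c1 | intermediate
13 | (2R,3R)-2-[(3,4-dimethoxyphenyl)(hydroxy)methyl]-3-[(E)-prop-1-en-1-yl]butane-1,4-diol, both carbinol epimers | OC[C@H](/C=C/C)[C@H](CO)C(O)c1ccc(OC)c(OC)c1 | intermediate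
14 | benzylic cation formed from 13 by loss of the benzylic hydroxyl | COc1ccc([CH+][C@@H](CO)[C@@H](/C=C/C)CO)cc1OC | intermediate (not isolated)
15 | {(2S,3R,4R)-2-(3,4-dimethoxyphenyl)-4-[(E)-prop-1-en-1-yl]tetrahydrofuran-3-yl}methanol | COc1ccc([C@H]2OC[C@H](/C=C/C)[C@@H]2CO)cc1OC | intermediate
16 | ozonide: {(2S,3R,4R)-2-(3,4-dimethoxyphenyl)-4-(5-methyl-1,2,4-trioxolan-3-yl)tetrahydrofuran-3-yl}methanol | COc1ccc([C@H]2OC[C@H](C3OOC(C)O3)[C@@H]2CO)cc1OC | intermediate (not isolated)
17 | hydroxy aldehyde: (3R,4R,5S)-5-(3,4-dimethoxyphenyl)-4-(hydroxymethyl)tetrahydrofuran-3-carbaldehyde | COc1ccc([C@H]2OC[C@H](C=O)[C@@H]2CO)cc1OC | intermediate (not isolated)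
18 | (1R,5R,6S)-6-(3,4-dimethoxyphenyl)-3,7-dioxabicyclo[3.3.0]octan-2-ol, both anomers | COc1ccc([C@H]2OC[C@H](C(O)OC3)[C@@H]23)cc1OC | intermediate
19 | (1R,5R,6S)-6-(3,4-dimethoxyphenyl)-3,7-dioxabicyclo[3.3.0]octan-2-one | COc1ccc([C@H]2OC[C@H](C(=O)OC3)[C@@H]23)cc1OC | intermediate
20 | (3R,4R,5S)-5-(3,4-dimethoxyphenyl)-4-(hydroxymethyl)-N-methoxy-N-methyltetrahydrofuran-3-carboxamide | COc1ccc([C@H]2OC[C@H](C(=O)N(C)OC)[C@@H]2CO)cc1OC | intermediate
21 | (3R,4R,5S)-4-{[(tert-butyldimethylsilyl)oxy]methyl}-5-(3,4-dimethoxyphenyl)-N-methoxy-N-methyltetrahydrofuran-3-carboxamide | COc1ccc([C@H]2OC[C@H](C(=O)N(C)OC)[C@@H]2CO[Si](C)(C)C(C)(C)C)cc1OC | intermediate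
22 | (3,4,5-trimethoxyphenyl)magnesium bromide (THF solution) | COc1cc([Mg]Br)cc(OC)c1OC | starting material
23 | magnesium hemiaminal: bromomagnesium alkoxide of the tetrahedral adduct of 22 to the amide carbonyl of 21 | COc1ccc([C@H]2OC[C@H](C(O[Mg]Br)(N(C)OC)c3cc(OC)c(OC)c(OC)c3)[C@@H]2CO[Si](C)(C)C(C)(C)C)cc1OC | intermediate (not isolated)
24 | [(3R,4R,5S)-4-{[(tert-butyldimethylsilyl)oxy]methyl}-5-(3,4-dimethoxyphenyl)tetrahydrofuran-3-yl](3,4,5-trimethoxyphenyl)methanone | COc1ccc([C@H]2OC[C@H](C(=O)c3cc(OC)c(OC)c(OC)c3)[C@@H]2CO[Si](C)(C)C(C)(C)C)cc1OC | intermediate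
25 | [(3R,4R,5S)-5-(3,4-dimethoxyphenyl)-4-(hydroxymethyl)tetrahydrofuran-3-yl](3,4,5-trimethoxyphenyl)methanone | COc1ccc([C@H]2OC[C@H](C(=O)c3cc(OC)c(OC)c(OC)c3)[C@@H]2CO)cc1OC | target

## Step count and risks

Total steps: 13. Longest linear sequence: 13 steps (1/2 → 25); every other building block (5, 10, 22) is commercial.

**Step 7 (cation ring closure, with the aldol that feeds it).** The triol can give oligomeric benzyl ethers or cation–alkene products, and the aldol adduct is prone to retro-aldol loss. The fallback sets out from lactone 9 and comes back at 15, replacing dehydration by benzylic C–H oxidation. Enolate 11 is alkylated with 4-(bromomethyl)-1,2-dimethoxybenzene (THF, −78 → −40 °C), anti to the propenyl group, to give (3R,4R)-3-(3,4-dimethoxybenzyl)-4-[(E)-prop-1-en-1-yl]dihydrofuran-2(3H)-one F1. LiAlH4 reduction gives (2R,3R)-2-(3,4-dimethoxybenzyl)-3-[(E)-prop-1-en-1-yl]butane-1,4-diol F2. DDQ (1.05 equiv, CH2Cl2, 4 Å sieves, 0 °C) then abstracts the electron-rich benzylic hydride and the C4 hydroxyl closes the ring through cation 14 to give 15, with no benzylic alcohol or Brønsted acid involved.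

**Step 8 (ozonolysis beside two electron-rich arenes).** Over-oxidation of the rings or the benzylic ether is possible. The fallback sets out from 15 and comes back at 18. Dihydroxylation of the propenyl group (OsO4 cat., NMO, acetone/H2O) gives 1-[(3R,4R,5S)-5-(3,4-dimethoxyphenyl)-4-(hydroxymethyl)tetrahydrofuran-3-yl]propane-1,2-diol F3. Glycol cleavage with NaIO4 (THF/H2O) releases hydroxy aldehyde 17, which closes to lactol 18.

**Step 10 (lactone opening to the hydroxy Weinreb amide).** The cis-fused lactone can re-form on work-up, giving low conversion. The fallback sets out from lactol 18 and comes back at 25, bypassing the lactone, the amide and the silyl group. Excess Grignard reagent 22 (3.5 equiv, THF, 0 °C → rt) adds to the open aldehyde form of 18 to give {(2S,3R,4R)-2-(3,4-dimethoxyphenyl)-4-[hydroxy(3,4,5-trimethoxyphenyl)methyl]tetrahydrofuran-3-yl}methanol F4 as a carbinol mixture. Activated MnO2 (CH2Cl2, rt) then oxidises only the benzylic secondary alcohol, leaving the primary alcohol, and gives 25 without any basic step after the ketone is formed.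

## Further compounds

F1 | step 7 | (3R,4R)-3-(3,4-dimethoxybenzyl)-4-[(E)-prop-1-en-1-yl]dihydrofuran-2(3H)-one | O=C1OC[C@H](/C=C/C)[C@H]1Cc1ccc(OC)c(OC)c1
F2 | step 7 | (2R,3R)-2-(3,4-dimethoxybenzyl)-3-[(E)-prop-1-en-1-yl]butane-1,4-diol | OC[C@H](/C=C/C)[C@H](CO)Cc1ccc(OC)c(OC)c1
F3 | step 8 | 1-[(3R,4R,5S)-5-(3,4-dimethoxyphenyl)-4-(hydroxymethyl)tetrahydrofuran-3-yl]propane-1,2-diol (diol diastereomers) | COc1ccc([C@H]2OC[C@H](C(O)C(C)O)[C@@H]2CO)cc1OC
F4 | step 10 | {(2S,3R,4R)-2-(3,4-dimethoxyphenyl)-4-[hydroxy(3,4,5-trimethoxyphenyl)methyl]tetrahydrofuran-3-yl}methanol (carbinol epimers) | COc1ccc([C@H]2OC[C@H](C(O)c3cc(OC)c(OC)c(OC)c3)[C@@H]2CO)cc1OC
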